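**Strategy.** The cyclopentene ring (C1, C2, C3, C3a, C7a; indene numbering of the core) is made from a six-membered cyclic sulfone in which SO2 sits between C1 and C2. A Ramberg–Bäcklund reaction expels SO2, contracts the ring by one atom and places the C1=C2 double bond regiospecifically in the strained trans-fused bicycle, erasing an auxiliary stereocentre at C1. The sulfone is a trans-fused thiadecalin dioxide formed by an intramolecular Diels–Alder reaction of a sulfonyl-tethered tetraene and tiglate. Two allylic stereocentres, C3 (chiral-pool hydroxy ester) and C1 (α-chloroaldehyde), steer the cycloaddition that sets C3a, C7a, C6 and C7.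

Key step: step 13

Remark on locants: in the text the core carbons carry the locants C1(Et)=C2–C3(Me)–C3a–C4(Me)=C5–C6(Et, dienyl)–C7(Me, CO2H)–C7a (C7a bonded to C1 and C3a); these are not the IUPAC locants of the names. β is the face of H-3a.
Assumption: in step 9 the antipode of the aminocatalyst is the one that delivers the R chloride; some erosion at C1 is tolerable because C1 is destroyed in step 13.

**Step 1**
Reactants: 1 methyl (R)-3-hydroxy-2-methylpropanoate
Product: 2 methyl (R)-3-[(tert-butyldimethylsilyl)oxy]-2-methylpropanoate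
Conditions: TBSCl, imidazole, CH2Cl2, 0 °C to rt
Reagents that add atoms: tert-butyldimethylsilyl chloride, CC(C)(C)[Si](C)(C)Cl
Why: Imidazole-promoted O-silylation of the primary alcohol should be clean; the stereocentre that becomes C3 comes from the chiral pool and is not touched.

**Step 2**
Reactants: 2 methyl (R)-3-[(tert-butyldimethylsilyl)oxy]-2-methylpropanoate
Product: 3 (R)-3-[(tert-butyldimethylsilyl)oxy]-2-methylpropanal
Conditions: DIBAL-H (1.05 equiv), CH2Cl2, −78 °C; aq. potassium sodium tartrate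
Reagents that add atoms: none
Why: Partial ester reduction through the tetrahedral aluminium hemiacetal, stable at −78 °C, should give the aldehyde (future C3a) without epimerising the α-centre; the aldehyde is used at once.

**Step 3**
Reactants: 3 (R)-3-[(tert-butyldimethylsilyl)oxy]-2-methylpropanal; 4 2-(triphenylphosphoranylidene)propanal
Product: 5 (2E,4S)-5-[(tert-butyldimethylsilyl)oxy]-2,4-dimethylpent-2-enal
Conditions: toluene, 90 °C
Reagents that add atoms: none
Why: Wittig olefination with a stabilised, non-basic formyl ylide should give the E-trisubstituted enal (C3a=C4) without touching C3.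

**Step 4**
Reactants: 5 (2E,4S)-5-[(tert-butyldimethylsilyl)oxy]-2,4-dimethylpent-2-enal; 6 2-(triphenylphosphoranylidene)butanal
Product: 7 (2E,4E,6S)-7-[(tert-butyldimethylsilyl)oxy]-2-ethyl-4,6-dimethylhepta-2,4-dienal
Conditions: toluene, 110 °C
Reagents that add atoms: none
Why: A second stabilised-ylide Wittig reaction should form C5=C6 with E geometry, which places the ethyl group cis to C4 (the "inside" position of the later diene).

**Step 5**
Reactants: 7 (2E,4E,6S)-7-[(tert-butyldimethylsilyl)oxy]-2-ethyl-4,6-dimethylhepta-2,4-dienal; 4 2-(triphenylphosphoranylidene)propanal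
Product: 8 (2E,4E,6E,8S)-9-[(tert-butyldimethylsilyl)oxy]-4-ethyl-2,6,8-trimethylnona-2,4,6-trienal
Conditions: toluene, 110 °C, dark
Reagents that add atoms: none
Why: A third Wittig reaction of the same type should add the E-configured C8=C9(Me) unit of the side chain.

**Step 6**
Reactants: 8 (2E,4E,6E,8S)-9-[(tert-butyldimethylsilyl)oxy]-4-ethyl-2,6,8-trimethylnona-2,4,6-trienal; 9 diethyl benzylphosphonate
Product: 10 tert-butyl{[(2S,3E,5E,7E,9E)-6-ethyl-2,4,8-trimethyl-10-phenyldeca-3,5,7,9-tetraen-1-yl]oxy}dimethylsilane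
Conditions: 9, NaH, THF, 0 °C; then 8, 0 °C to rt, dark
Reagents that add atoms: none
Why: Horner–Wadsworth–Emmons olefination with a benzylic phosphonate anion should give the E-styryl terminus; no base-sensitive group is present yet.

**Step 7**
Reactants: 10 tert-butyl{[(2S,3E,5E,7E,9E)-6-ethyl-2,4,8-trimethyl-10-phenyldeca-3,5,7,9-tetraen-1-yl]oxy}dimethylsilane
Product: 11 (2S,3E,5E,7E,9E)-6-ethyl-2,4,8-trimethyl-10-phenyldeca-3,5,7,9-tetraen-1-ol
Conditions: TBAF, THF, 0 °C to rt
Reagents that add atoms: none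
Why: Fluoride cleavage of the silyl ether is neutral towards the acid-sensitive tetraene.

**Step 8**
Reactants: 11 (2S,3E,5E,7E,9E)-6-ethyl-2,4,8-trimethyl-10-phenyldeca-3,5,7,9-tetraen-1-ol
Product: 12 S-[(2S,3E,5E,7E,9E)-6-ethyl-2,4,8-trimethyl-10-phenyldeca-3,5,7,9-tetraen-1-yl] ethanethioate
Conditions: PPh3, DIAD, THF, 0 °C (betaine preformed); then 11, AcSH, dark
Reagents that add atoms: thioacetic acid, CC(=O)S
Why: Mitsunobu thioesterification is an SN2 displacement at the primary carbon (future C2) and should leave C3 and the polyene untouched.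

**Step 9**
Reactants: 13 butanal; 14 methyl 2-(triphenylphosphoranylidene)propanoate
Product: 16 methyl (2E,4R)-4-chloro-2-methylhex-2-enoate, via (R)-2-chlorobutanal 15 (not isolated)
Conditions: NCS, trans-2,5-diphenylpyrrolidine (10 mol%, antipode per assumption), CH2Cl2, 0 °C to rt; then 14, 0 °C
Reagents that add atoms: N-chlorosuccinimide, O=C1CCC(=O)N1Cl
Why: Enamine catalysis directs chlorine transfer to one face of the butanal enamine and sets C1 (R); the configurationally labile α-chloro aldehyde is trapped at once by Wittig reaction with the stabilised ylide, which should give the E-enoate (future dienophile C7=C7a).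

**Step 10**
Reactants: 12 S-[(2S,3E,5E,7E,9E)-6-ethyl-2,4,8-trimethyl-10-phenyldeca-3,5,7,9-tetraen-1-yl] ethanethioate; 16 methyl (2E,4R)-4-chloro-2-methylhex-2-enoate
Product: 18 methyl (2E,4S)-4-{[(2S,3E,5E,7E,9E)-6-ethyl-2,4,8-trimethyl-10-phenyldeca-3,5,7,9-tetraen-1-yl]sulfanyl}-2-methylhex-2-enoate, via tetraene thiol 17 (not isolated)
Conditions: K2CO3, MeOH/THF (degassed), 0 °C, dark; then 16, 0 °C to rt
Reagents that add atoms: none
Why: Methanolysis of the thioacetate gives the thiolate, which should displace the secondary allylic chloride by SN2 with inversion (C1 becomes S); SN2′ is blocked by the fully substituted α-carbon.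

**Step 11**
Reactants: 18 methyl (2E,4S)-4-{[(2S,3E,5E,7E,9E)-6-ethyl-2,4,8-trimethyl-10-phenyldeca-3,5,7,9-tetraen-1-yl]sulfanyl}-2-methylhex-2-enoate
Product: 19 methyl (2E,4S)-4-{[(2S,3E,5E,7E,9E)-6-ethyl-2,4,8-trimethyl-10-phenyldeca-3,5,7,9-tetraen-1-yl]sulfonyl}-2-methylhex-2-enoate
Conditions: (NH4)6Mo7O24·4H2O (10 mol%), 30% H2O2, EtOH/THF, 0 °C, dark
Reagents that add atoms: hydrogen peroxide, OO
Why: Molybdenum-peroxo species transfer oxygen to nucleophilic sulfur much faster than to C=C bonds, so the sulfide should reach the sulfone without epoxidation of the tetraene or the electron-poor enoate; the product is kept free of base.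

**Step 12**
Reactants: 19 methyl (2E,4S)-4-{[(2S,3E,5E,7E,9E)-6-ethyl-2,4,8-trimethyl-10-phenyldeca-3,5,7,9-tetraen-1-yl]sulfonyl}-2-methylhex-2-enoate
Product: 20 methyl 1α,7β-diethyl-4β,5,8β-trimethyl-7α-[(1E,3E)-2-methyl-4-phenylbuta-1,3-dien-1-yl]-3,4,4aβ,7,8,8aα-hexahydro-1H-isothiochromene-8α-carboxylate 2,2-dioxide (trans-fused; ethyl at C1 and methyl at C3 equatorial)
Conditions: toluene (0.01 M), BHT, 115 °C, sealed tube, dark
Reagents that add atoms: none
Why: Thermal intramolecular Diels–Alder reaction through the chair-like, tether-anti, ester-endo transition state: A(1,3) strain holds H-3 in the diene plane (against the C4 methyl) and H-1 in the dienophile plane (against the C7 methyl), so both tether substituents are equatorial and one diene face is attacked, which should set C3a and C7a (trans), while the E-enoate and the inside-ethyl/outside-dienyl diene geometry are transcribed into C7 and C6.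

**Step 13**
Reactants: 20 trans-fused thiadecalin dioxide (name as in step 12)
Product: 23 methyl (1R,3aR,4R,5S,7aS)-3,5-diethyl-1,4,7-trimethyl-5-[(1E,3E)-2-methyl-4-phenylbuta-1,3-dien-1-yl]-3a,4,5,7a-tetrahydro-1H-indene-4-carboxylate, via α-chloro sulfone 21 (not isolated), via episulfone 22 (not isolated)
Conditions: LDA (1.05 equiv), THF, −78 °C; added to C2Cl6, THF, −78 °C; then t-BuOK (3 equiv), −78 °C to rt
Reagents that add atoms: none
Why: Ramberg–Bäcklund reaction: kinetic lithiation at the less hindered C2 and chlorine transfer from C2Cl6 give α-chloro sulfone 21, then t-BuOK removes H-1 and the carbanion displaces chloride across sulfur. The thiirane dioxide ring of 22 closes by this 3-exo-tet 1,3-elimination, and cheletropic loss of SO2 contracts the six-membered ring (C1–S–C2–C3–C3a–C7a) to the cyclopentene by one atom, with the extrusion of SO2 paying for the strain of the trans-fused ring. No stereocentre is created: C3, C3a and C7a are untouched and the auxiliary centres at C1 and C2 vanish, so both C2-chloro epimers, any C1 epimer and any C1-chlorinated regioisomer should converge on one alkene. The selectivity needed is positional, C1=C2 and not the more stable C1=C7a isomer, and the mechanism secures it because the double bond can only form between the two former α-sulfonyl carbons. The ester at C7 has no α-hydrogen and is shielded by two quaternary carbons, so it should survive both bases.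

**Step 14**
Reactants: 23 methyl ester (name as in step 13)
Product: 24 (1R,3aR,4R,5S,7aS)-3,5-diethyl-1,4,7-trimethyl-5-[(1E,3E)-2-methyl-4-phenylbuta-1,3-dien-1-yl]-3a,4,5,7a-tetrahydro-1H-indene-4-carboxylic acid (target)
Conditions: NaSEt, DMF, 80 °C; then 1 M HCl
Reagents that add atoms: none
Why: The ester carbonyl is too shielded for acyl attack, so the methyl group is removed by SN2 attack of thiolate at O–CH3 (BAl2 dealkylation); acidification should give the acid with every stereocentre untouched.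

**Compound list**
1 | methyl (R)-3-hydroxy-2-methylpropanoate | OC[C@@H](C)C(=O)OC | starting material
2 | methyl (R)-3-[(tert-butyldimethylsilyl)oxy]-2-methylpropanoate | CC(C)(C)[Si](C)(C)OC[C@@H](C)C(=O)OC | intermediate
3 | (R)-3-[(tert-butyldimethylsilyl)oxy]-2-methylpropanal | CC(C)(C)[Si](C)(C)OC[C@@H](C)C=O | intermediate
4 | 2-(triphenylphosphoranylidene)propanal | CC(C=O)=P(c1ccccc1)(c1ccccc1)c1ccccc1 | starting material
5 | (2E,4S)-5-[(tert-butyldimethylsilyl)oxy]-2,4-dimethylpent-2-enal | CC(C)(C)[Si](C)(C)OC[C@@H](C)/C=C(C)/C=O | intermediate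
6 | 2-(triphenylphosphoranylidene)butanal | CCC(C=O)=P(c1ccccc1)(c1ccccc1)c1ccccc1 | starting material
7 | (2E,4E,6S)-7-[(tert-butyldimethylsilyl)oxy]-2-ethyl-4,6-dimethylhepta-2,4-dienal | CC(C)(C)[Si](C)(C)OC[C@@H](C)/C=C(C)/C=C(CC)/C=O | intermediate
8 | (2E,4E,6E,8S)-9-[(tert-butyldimethylsilyl)oxy]-4-ethyl-2,6,8-trimethylnona-2,4,6-trienal | CC(C)(C)[Si](C)(C)OC[C@@H](C)/C=C(C)/C=C(CC)/C=C(C)/C=O | intermediate
9 | diethyl benzylphosphonate | CCOP(=O)(Cc1ccccc1)OCC | starting material
10 | tert-butyl{[(2S,3E,5E,7E,9E)-6-ethyl-2,4,8-trimethyl-10-phenyldeca-3,5,7,9-tetraen-1-yl]oxy}dimethylsilane | CC(C)(C)[Si](C)(C)OC[C@@H](C)/C=C(C)/C=C(CC)/C=C(C)/C=C/c1ccccc1 | intermediate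
11 | (2S,3E,5E,7E,9E)-6-ethyl-2,4,8-trimethyl-10-phenyldeca-3,5,7,9-tetraen-1-ol | OC[C@@H](C)/C=C(C)/C=C(CC)/C=C(C)/C=C/c1ccccc1 | intermediate
12 | S-[(2S,3E,5E,7E,9E)-6-ethyl-2,4,8-trimethyl-10-phenyldeca-3,5,7,9-tetraen-1-yl] ethanethioate | CC(=O)SC[C@@H](C)/C=C(C)/C=C(CC)/C=C(C)/C=C/c1ccccc1 | intermediate
13 | butanal | CCCC=O | starting material
14 | methyl 2-(triphenylphosphoranylidene)propanoate | COC(=O)C(C)=P(c1ccccc1)(c1ccccc1)c1ccccc1 | starting material
15 | (R)-2-chlorobutanal (not isolated) | CC[C@@H](Cl)C=O | intermediate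
16 | methyl (2E,4R)-4-chloro-2-methylhex-2-enoate | CC[C@@H](Cl)/C=C(C)/C(=O)OC | intermediate
17 | (2S,3E,5E,7E,9E)-6-ethyl-2,4,8-trimethyl-10-phenyldeca-3,5,7,9-tetraene-1-thiol (not isolated; present as thiolate) | SC[C@@H](C)/C=C(C)/C=C(CC)/C=C(C)/C=C/c1ccccc1 | intermediate
18 | methyl (2E,4S)-4-{[(2S,3E,5E,7E,9E)-6-ethyl-2,4,8-trimethyl-10-phenyldeca-3,5,7,9-tetraen-1-yl]sulfanyl}-2-methylhex-2-enoate | COC(=O)/C(C)=C/[C@H](CC)SC[C@@H](C)/C=C(C)/C=C(CC)/C=C(C)/C=C/c1ccccc1 | intermediate
19 | methyl (2E,4S)-4-{[(2S,3E,5E,7E,9E)-6-ethyl-2,4,8-trimethyl-10-phenyldeca-3,5,7,9-tetraen-1-yl]sulfonyl}-2-methylhex-2-enoate | COC(=O)/C(C)=C/[C@H](CC)S(=O)(=O)C[C@@H](C)/C=C(C)/C=C(CC)/C=C(C)/C=C/c1ccccc1 | intermediate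
20 | methyl 1α,7β-diethyl-4β,5,8β-trimethyl-7α-[(1E,3E)-2-methyl-4-phenylbuta-1,3-dien-1-yl]-3,4,4aβ,7,8,8aα-hexahydro-1H-isothiochromene-8α-carboxylate 2,2-dioxide (trans-fused) | CC[C@@H]1S(=O)(=O)C[C@@H](C)[C@@H]2C(C)=C[C@@](/C=C(C)/C=C/c3ccccc3)(CC)[C@](C)(C(=O)OC)[C@@H]12 | intermediate
21 | 3-chloro derivative of 20 (chlorine on C2 of the core, both epimers; not isolated) | CC[C@@H]1S(=O)(=O)C(Cl)[C@@H](C)[C@@H]2C(C)=C[C@@](/C=C(C)/C=C/c3ccccc3)(CC)[C@](C)(C(=O)OC)[C@@H]12 | intermediate
22 | episulfone: thiirane 1,1-dioxide spanning C1 and C2 of the trans-fused hydrindene methyl ester (configuration at C1/C2 not defined; not isolated) | CCC12C(S1(=O)=O)[C@@H](C)[C@@H]3C(C)=C[C@@](/C=C(C)/C=C/c4ccccc4)(CC)[C@](C)(C(=O)OC)[C@@H]23 | intermediate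
23 | methyl (1R,3aR,4R,5S,7aS)-3,5-diethyl-1,4,7-trimethyl-5-[(1E,3E)-2-methyl-4-phenylbuta-1,3-dien-1-yl]-3a,4,5,7a-tetrahydro-1H-indene-4-carboxylate | CCC1=C[C@@H](C)[C@@H]2C(C)=C[C@@](/C=C(C)/C=C/c3ccccc3)(CC)[C@](C)(C(=O)OC)[C@@H]12 | intermediate
24 | (1R,3aR,4R,5S,7aS)-3,5-diethyl-1,4,7-trimethyl-5-[(1E,3E)-2-methyl-4-phenylbuta-1,3-dien-1-yl]-3a,4,5,7a-tetrahydro-1H-indene-4-carboxylic acid | CCC1=C[C@@H](C)[C@@H]2C(C)=C[C@@](/C=C(C)/C=C/c3ccccc3)(CC)[C@](C)(C(=O)O)[C@@H]12 | target

**Step count.** Total: 14 steps. Longest linear sequence: 13 steps (steps 1–8 and 10–14).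

**Steps most likely to fail**

1. Step 13 (key step). The risk is that removal of the hindered tertiary H-1 of 21 is slow, so that chlorine exchange, over-chlorination at C2 or base-induced decomposition outruns the 1,3-closure. The fallback moves the halogen to C1 before the cycloaddition and keeps the ring contraction. It sets out from 19: the acidic γ-hydrogen at C1 is replaced by chlorine (NCS, K2CO3, THF, 0 °C) to give the acyclic C1-chloro sulfone F1. Thermal intramolecular Diels–Alder reaction of F1 (toluene, BHT, 110 °C; facial control then rests on C3 alone) should give the bicyclic tertiary α-chloro sulfone F2. t-BuOK in THF then deprotonates the unhindered C2, which displaces the tertiary chloride to give episulfone 22 and, after loss of SO2, 23, where the route is rejoined.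

2. Step 12. The risk is slow bond formation at the tetrasubstituted diene terminus, so that [1,5]-hydrogen shifts in the cis-ethyl diene or leakage through the cis-fused (tether-endo) transition state compete. The fallback raises the dienophile to the aldehyde oxidation level so that the cycloaddition should run near room temperature, thermally or with Me2AlCl. It sets out from 19: DIBAL-H (CH2Cl2, −78 °C) gives the allylic alcohol F3, MnO2 gives the enal F4, and cycloaddition gives the bicyclic aldehyde F5. Pinnick oxidation (NaClO2, NaH2PO4, 2-methyl-2-butene) gives the acid F6, and TMSCHN2 in MeOH/toluene returns the methyl ester 20.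

3. Step 11. The risk is oxygen transfer to the electron-rich tetraene, or [2,3]-sigmatropic leakage of the intermediate allylic sulfoxide with loss of C1 configuration and enoate geometry. The fallback brings sulfur in at the sulfone oxidation level. It sets out from alcohol 11: I2, PPh3 and imidazole give the iodide F7, and displacement with sodium 3-methoxy-3-oxopropane-1-sulfinate (DMSO) gives the β-sulfonyl ester F8. NaOMe liberates the sulfinate F9 by retro-Michael reaction, and S-alkylation of F9 with chloride 16 (DMF, inversion at C1) gives sulfone 19 directly.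

**Further compounds**
F1 | step 13 | methyl (E)-4-chloro-4-{[(2S,3E,5E,7E,9E)-6-ethyl-2,4,8-trimethyl-10-phenyldeca-3,5,7,9-tetraen-1-yl]sulfonyl}-2-methylhex-2-enoate (both C4 epimers) | COC(=O)/C(C)=C/C(Cl)(CC)S(=O)(=O)C[C@@H](C)/C=C(C)/C=C(CC)/C=C(C)/C=C/c1ccccc1
F2 | step 13 | 1-chloro derivative of 20 (chlorine on C1 of the core, both epimers) | CCC1(Cl)S(=O)(=O)C[C@@H](C)[C@@H]2C(C)=C[C@@](/C=C(C)/C=C/c3ccccc3)(CC)[C@](C)(C(=O)OC)[C@@H]12
F3 | step 12 | (2E,4S)-4-{[(2S,3E,5E,7E,9E)-6-ethyl-2,4,8-trimethyl-10-phenyldeca-3,5,7,9-tetraen-1-yl]sulfonyl}-2-methylhex-2-en-1-ol | OC/C(C)=C/[C@H](CC)S(=O)(=O)C[C@@H](C)/C=C(C)/C=C(CC)/C=C(C)/C=C/c1ccccc1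
F4 | step 12 | (2E,4S)-4-{[(2S,3E,5E,7E,9E)-6-ethyl-2,4,8-trimethyl-10-phenyldeca-3,5,7,9-tetraen-1-yl]sulfonyl}-2-methylhex-2-enal | O=C/C(C)=C/[C@H](CC)S(=O)(=O)C[C@@H](C)/C=C(C)/C=C(CC)/C=C(C)/C=C/c1ccccc1
F5 | step 12 | 8α-carbaldehyde analogue of 20 (same skeleton and configuration, CHO in place of CO2Me) | CC[C@@H]1S(=O)(=O)C[C@@H](C)[C@@H]2C(C)=C[C@@](/C=C(C)/C=C/c3ccccc3)(CC)[C@](C)(C=O)[C@@H]12
F6 | step 12 | 8α-carboxylic acid analogue of 20 | CC[C@@H]1S(=O)(=O)C[C@@H](C)[C@@H]2C(C)=C[C@@](/C=C(C)/C=C/c3ccccc3)(CC)[C@](C)(C(=O)O)[C@@H]12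
F7 | step 11 | [(1E,3E,5E,7E,9S)-10-iodo-5-ethyl-3,7,9-trimethyldeca-1,3,5,7-tetraen-1-yl]benzene | IC[C@@H](C)/C=C(C)/C=C(CC)/C=C(C)/C=C/c1ccccc1
F8 | step 11 | methyl 3-{[(2S,3E,5E,7E,9E)-6-ethyl-2,4,8-trimethyl-10-phenyldeca-3,5,7,9-tetraen-1-yl]sulfonyl}propanoate | COC(=O)CCS(=O)(=O)C[C@@H](C)/C=C(C)/C=C(CC)/C=C(C)/C=C/c1ccccc1
F9 | step 11 | sodium (2S,3E,5E,7E,9E)-6-ethyl-2,4,8-trimethyl-10-phenyldeca-3,5,7,9-tetraene-1-sulfinate | [Na+].[O-]S(=O)C[C@@H](C)/C=C(C)/C=C(CC)/C=C(C)/C=C/c1ccccc1
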